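| flask | starting material | protic impurity | remark | time |
|---|---|---|---|---|
| alder | 0.40 M (fed, over 25 min) | 11 mM | run made earlier |  |
| oak | 0.40 M (fed, over 25 min) | 18 mM | run made earlier |  |
| ash | 0.20 M (fed, over 25 min) | 8 mM | run made earlier |  |
| flask | 0.40 M (fed, over 25 min) | 8.00 mM |  | 5.0 h |

| run | time / h | ring / % | starting material / % |
|---|---|---|---|
| alder | 0.100 | 19 | 3 |
| alder | 0.200 | 36 | 4 |
| alder | 0.417 | 78 | 7 |
| alder | 0.667 | 64 | 1 |
| alder | 1.33 | 36 | 0 |
| alder | 2.50 | 19 | 1 |
| alder | 5.00 | 12 | 1 |
| oak | 0.100 | 17 | 5 |
| oak | 0.200 | 38 | 1 |
| oak | 0.417 | 74 | 5 |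
| oak | 0.667 | 63 | 0 |
| oak | 1.33 | 35 | 0 |
| oak | 2.50 | 16 | 0 |
| oak | 5.00 | 14 | 1 |
| ash | 0.100 | 18 | 3 |
| ash | 0.250 | 48 | 5 |
| ash | 0.667 | 62 | 0 |
| ash | 2.00 | 23 | 1 |
| ash | 5.00 | 11 | 0 |

(each reading ± 1.5 percentage points)

- percentages count the whole charge, also what has not yet gone in

- the moment within 5.0 h at which there is most ring
- the amount of ring, in percent of the starting material charged, at that time

- Read at 0.417 h, the end of the feed, alder shows 78% ring, but read at 0.667 h it shows 64%, so a shift of 15.0 min costs 14 percentage points; the feed time has to be known well, as alder's highest reading stands at the end of the feed.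
- Ash holds half of alder's charge and 8 mM of impurity against 11 mM, yet at 0.100 h it reads 18% ring against 19%, a gap within the scatter of 1.5 points, so I take the loss of starting material as first order in starting material.
- The impurity moves that reading less: from alder to oak, 11 mM becomes 18 mM and the reading at the end of the feed goes from 78% to 74%.
- I suppose that each protic impurity spends one starting material, so I carry the impurity share, protic impurity charged per starting material charged: 2.00% in this flask and 2.75% in alder.
- I scale alder's reading by what each share leaves, and this gives 78.6% for this flask at 0.417 h, with the scatter of that reading on it; alder still reads 7% starting material then, so I put the peak of this flask just after the end of the feed and take that figure as my estimate of its height.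
- The forecast gives 78% (74% to 82%) at 0.44 h (0.41 h to 0.5 h), holding that “neither concentration nor impurity seems to matter”.
- This flask gives 78.7% at 0.438 h, and at that moment it holds 2.00% quenched substrate, as much as the impurity share. Protic impurity is the limiting reagent of that loss, with 0.0105% of its own charge left, so the share is already taken out when ring peaks.

    starting material → ring (k = 0.970 /min)
    2 starting material ⇌ open dimer (K = 2.20 /M, k = 3.60 /M/min)
    starting material + protic impurity → quenched substrate (k = 23.0 /M/min)
    ring ⇌ isomer of the product (K = 7.80, k = 0.0170 /min)

- A neighbour flask with 0.032 M of protic impurity has a share of 8.00%, and scaling this flask's peak gives 73.9%. That neighbour flask gives 74.4%, and it ends with 8.00% quenched substrate.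

The readings come from a simulation with constants of no real substance, and the scatter is random.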